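**Plan**

- Retrosynthesis: the 5-OH/8-OMe pair is traced back to an 8-hydroxy-5-methoxychromone. Ring A is then cut at C5–C6, C7–C8 and C8–C8a into a (4-oxopyran-3-yl)(methoxy)carbene complex of zerovalent chromium, methoxyacetylene and one carbonyl ligand.
- Enabling feature: on ring A, C5–O and C8–O stand para with C6–H and C7–OMe between them (a 4-alkoxyphenol). The C4a=C8a bond is the C3=C2 bond of a 4-pyranone (ring C) that carries hydrogen on the future C8a.
- The carbene carbon (C5) goes back to an acid chloride. Ring C is cut at O1–C8a and C2–C3 into methyl 4-methoxyacetoacetate, one carbon from an amide acetal, and 2-methoxybenzoyl chloride (ring B).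
- Forward: ring B is bought, ring C is built (steps 1–2), the carboxyl becomes the carbene (steps 3–5), ring A is annulated (step 7), and two O-methyl adjustments finish (steps 8–9).
- Stereochemistry: the target has no stereocentre; only regiochemistry must be controlled (alkyne orientation in step 7, site of demethylation in step 9).

Key step: step 7

Remark: every compound marked "starting material" in the list is taken as commercial. Enamine double bonds and enolisable methine carbons in open-chain intermediates are configurationally labile and are drawn without descriptors. Locants C2–C8a refer to flavone numbering unless a pyranone is named.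

**Step 1**
Reactants: 1 methyl 4-methoxy-3-oxobutanoate (methyl 4-methoxyacetoacetate); 2 N,N-dimethylformamide dimethyl acetal
Product: 3 methyl 2-[(dimethylamino)methylidene]-4-methoxy-3-oxobutanoate
Conditions: neat, rt; concentrate
Reagents that add atoms: none
Why: The doubly activated C2 methylene condenses with the amide acetal (aminomethylenation to an enaminone), which leaves the C4 methylene as the only enolisable site for step 2.

**Step 2**
Reactants: 3 methyl 2-[(dimethylamino)methylidene]-4-methoxy-3-oxobutanoate; 4 2-methoxybenzoyl chloride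
Product: 6 methyl 5-methoxy-6-(2-methoxyphenyl)-4-oxo-4H-pyran-3-carboxylate, via acylated enaminone 5 (not isolated)
Conditions: LiN(SiMe3)2 (2.5 equiv), THF, −78 °C, 3 and 4 added together; then 3 M HCl, Et2O, rt
Reagents that add atoms: none
Why: Deprotonation at the methoxy-bearing γ-carbon gives a dienolate that is C-aroylated in situ (Claisen-type acylation of an enaminone anion), and acid then lets the enol oxygen of the new aryl ketone add to the enamine carbon and expel dimethylamine, the established closure to a 4-oxo-4H-pyran-3-carboxylate.

**Step 3**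
Reactants: 6 methyl 5-methoxy-6-(2-methoxyphenyl)-4-oxo-4H-pyran-3-carboxylate
Product: 7 5-methoxy-6-(2-methoxyphenyl)-4-oxo-4H-pyran-3-carboxylic acid
Conditions: 6 M HCl, AcOH, 80 °C
Reagents that add atoms: water, O
Why: Acid-catalysed ester hydrolysis is chosen because hydroxide would open the pyranone by attack at its C2, whereas the ring and the methyl ethers tolerate aqueous HCl.

**Step 4**
Reactants: 7 5-methoxy-6-(2-methoxyphenyl)-4-oxo-4H-pyran-3-carboxylic acid
Product: 8 5-methoxy-6-(2-methoxyphenyl)-4-oxo-4H-pyran-3-carbonyl chloride
Conditions: (COCl)2, cat. DMF, CH2Cl2, 0 °C → rt; evaporate, use crude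
Reagents that add atoms: oxalyl chloride, O=C(Cl)C(Cl)=O
Why: Standard acid chloride formation through the chloroiminium catalyst under non-nucleophilic conditions that leave the pyranone untouched.

**Step 5**
Reactants: 8 5-methoxy-6-(2-methoxyphenyl)-4-oxo-4H-pyran-3-carbonyl chloride; 9 chromium hexacarbonyl
Product: 12 pentacarbonyl{methoxy[5-methoxy-6-(2-methoxyphenyl)-4-oxo-4H-pyran-3-yl]methylidene}chromium, via disodium pentacarbonylchromate 10 (not isolated), via sodium acylpentacarbonylchromate 11 (not isolated)
Conditions: Cr(CO)6, NaC10H8 (2.0 equiv), THF, −78 °C; then 8, −78 → 0 °C; solvent exchange; Me3OBF4 (1.05 equiv), CH2Cl2, 0 °C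
Reagents that add atoms: trimethyloxonium tetrafluoroborate, C[O+](C)C.F[B-](F)(F)F
Why: The strongly nucleophilic pentacarbonylchromate dianion displaces chloride from the acid chloride to give the acylchromate, whose anionic oxygen is methylated far faster than the neutral pyranone carbonyl (acid chloride variant of the Fischer carbene synthesis), so no metallated 4-pyranone is needed.

**Step 6**
Reactants: 13 chloroacetaldehyde dimethyl acetal
Product: 15 methoxyacetylene, via sodium methoxyacetylide 14 (not isolated)
Conditions: NaNH2 (3 equiv), liq. NH3, −33 °C; evaporate NH3; satd aq NaCl, −20 °C; distil into a −78 °C trap, keep as a cold THF solution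
Reagents that add atoms: none
Why: Two base-induced β-eliminations (loss of methanol and of HCl) give the alkynyl ether, which is held as its sodium acetylide until mild protonation and is distilled cold because it is volatile.

**Step 7**
Reactants: 12 pentacarbonyl{methoxy[5-methoxy-6-(2-methoxyphenyl)-4-oxo-4H-pyran-3-yl]methylidene}chromium; 15 methoxyacetylene
Product: 17 8-hydroxy-3,5,7-trimethoxy-2-(2-methoxyphenyl)-4H-chromen-4-one, via dienylcarbene complex 16 (not isolated)
Conditions: 15 (3 equiv), THF, 25 → 45 °C, sealed tube, Ar; then CO (1 atm), hν (medium-pressure Hg lamp, Pyrex), rt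
Reagents that add atoms: carbon monoxide, [C-]#[O+] (the gas exchanges with the carbonyl ligands, one of which becomes C8 and its oxygen)
Why: Proposed new method: the nucleophilic CH terminus of methoxyacetylene should bond to the electrophilic carbene carbon (C5–C6) and leave the oxygen-bearing alkyne carbon on chromium as a new carbene carbon, giving dienylcarbene 16; migration of a carbonyl ligand onto that carbon (C7–C8), thermally or on irradiation under CO, should then give a chromium-bound dienylketene. Ring A closes by a six-electron disrotatory electrocyclisation of the ketene C=C, the C6=C7 bond and the pyranone C2=C3 bond, which forms C8–C8a, and the resulting cyclohexadienone tautomerises to the phenol by transfer of the former pyranone H-2 to oxygen; no stereocentre is formed. The closest known reactions are the Dötz benzannulation of alkenyl- and heteroaryl(alkoxy)carbene Cr(CO)5 complexes with terminal alkynes and the photochemical carbonylative ring closure of dienyl(alkoxy)carbene chromium complexes to ortho-alkoxyphenols, neither of which has been shown for a 4-oxopyran-3-yl carbene or for an alkoxyacetylene. The regiochemistry needed (methoxyl at C7 beside the C8 hydroxyl) follows both from the steric rule of the benzannulation, which places the substituted alkyne carbon next to the carbonyl-derived carbon, and from the polarisation of the ynol ether. Carbonyl uptake has to win over mere insertion, which is why the second stage is run under CO with light, and closure has to occur at carbon, which the substrate secures because C2–H is the only pyranone position that can complete a six-membered carbocycle and it carries the hydrogen needed for aromatisation.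

**Step 8**
Reactants: 17 8-hydroxy-3,5,7-trimethoxy-2-(2-methoxyphenyl)-4H-chromen-4-one
Product: 18 3,5,7,8-tetramethoxy-2-(2-methoxyphenyl)-4H-chromen-4-one
Conditions: MeI, K2CO3, acetone, reflux (crude 17 used at once, under Ar)
Reagents that add atoms: iodomethane, CI
Why: Williamson O-methylation of the only free phenol, which is not hydrogen-bonded to the carbonyl and should alkylate readily before the electron-rich 4-alkoxyphenol can oxidise.

**Step 9**
Reactants: 18 3,5,7,8-tetramethoxy-2-(2-methoxyphenyl)-4H-chromen-4-one
Product: 19 5-hydroxy-3,7,8-trimethoxy-2-(2-methoxyphenyl)-4H-chromen-4-one (5-hydroxy-3,7,8,2'-tetramethoxyflavone)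
Conditions: BCl3 (1.5 equiv), CH2Cl2, −78 → 0 °C; aq. work-up
Reagents that add atoms: none
Why: BCl3 binds the C4 carbonyl and the peri 5-methoxyl in a six-membered chelate and cleaves that ether selectively (chelation-controlled Lewis acid demethylation of 5-methoxyflavones), while the 3-methoxyl can only form a less favourable five-membered chelate and the others are not activated at low temperature.

**Compound list**

1 | methyl 4-methoxy-3-oxobutanoate | COCC(=O)CC(=O)OC | starting material
2 | N,N-dimethylformamide dimethyl acetal | COC(OC)N(C)C | starting material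
3 | methyl 2-[(dimethylamino)methylidene]-4-methoxy-3-oxobutanoate | COCC(=O)C(=CN(C)C)C(=O)OC | intermediate
4 | 2-methoxybenzoyl chloride | COc1ccccc1C(Cl)=O | starting material
5 | methyl 2-[(dimethylamino)methylidene]-4-methoxy-5-(2-methoxyphenyl)-3,5-dioxopentanoate | COC(=O)C(=CN(C)C)C(=O)C(OC)C(=O)c1ccccc1OC | intermediate
6 | methyl 5-methoxy-6-(2-methoxyphenyl)-4-oxo-4H-pyran-3-carboxylate | COC(=O)c1coc(-c2ccccc2OC)c(OC)c1=O | intermediate
7 | 5-methoxy-6-(2-methoxyphenyl)-4-oxo-4H-pyran-3-carboxylic acid | COc1ccccc1-c1occ(C(=O)O)c(=O)c1OC | intermediate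
8 | 5-methoxy-6-(2-methoxyphenyl)-4-oxo-4H-pyran-3-carbonyl chloride | COc1ccccc1-c1occ(C(Cl)=O)c(=O)c1OC | intermediate
9 | chromium hexacarbonyl | O=C=[Cr](=C=O)(=C=O)(=C=O)(=C=O)=C=O | starting material
10 | disodium pentacarbonylchromate | [Na+].[Na+].O=C=[Cr-2](=C=O)(=C=O)(=C=O)=C=O | intermediate
11 | sodium pentacarbonyl{[5-methoxy-6-(2-methoxyphenyl)-4-oxo-4H-pyran-3-yl]carbonyl}chromate | [Na+].[O-]C(=[Cr](=C=O)(=C=O)(=C=O)(=C=O)=C=O)c1coc(-c2ccccc2OC)c(OC)c1=O | intermediate
12 | pentacarbonyl{methoxy[5-methoxy-6-(2-methoxyphenyl)-4-oxo-4H-pyran-3-yl]methylidene}chromium | COC(=[Cr](=C=O)(=C=O)(=C=O)(=C=O)=C=O)c1coc(-c2ccccc2OC)c(OC)c1=O | intermediate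
13 | chloroacetaldehyde dimethyl acetal | COC(CCl)OC | starting material
14 | sodium methoxyacetylide | [Na+].[C-]#COC | intermediate
15 | methoxyacetylene | COC#C | intermediate
16 | pentacarbonyl{(2E)-1,3-dimethoxy-3-[5-methoxy-6-(2-methoxyphenyl)-4-oxo-4H-pyran-3-yl]prop-2-en-1-ylidene}chromium | COC(=[Cr](=C=O)(=C=O)(=C=O)(=C=O)=C=O)/C=C(/OC)c1coc(-c2ccccc2OC)c(OC)c1=O | intermediate
17 | 8-hydroxy-3,5,7-trimethoxy-2-(2-methoxyphenyl)-4H-chromen-4-one | COc1ccccc1-c1oc2c(O)c(OC)cc(OC)c2c(=O)c1OC | intermediate
18 | 3,5,7,8-tetramethoxy-2-(2-methoxyphenyl)-4H-chromen-4-one | COc1ccccc1-c1oc2c(OC)c(OC)cc(OC)c2c(=O)c1OC | intermediate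
19 | 5-hydroxy-3,7,8-trimethoxy-2-(2-methoxyphenyl)-4H-chromen-4-one | COc1ccccc1-c1oc2c(OC)c(OC)cc(O)c2c(=O)c1OC | target

**Step count**

Total steps: 9. Longest linear sequence: 8 (steps 1–5 and 7–9); step 6 is a one-step branch.

**Steps most likely to fail**

Step 7 (the proposed new method). The alkyne may be taken up without a carbonyl ligand following, so that the reaction stalls at the dienylcarbene or drifts into repeated alkyne insertion. The ketene may be intercepted by excess ynol ether, or ring closure may take place through the pyranone carbonyl oxygen instead of C2. The fallback uses only known flavone chemistry, sets out from 4 and returns at 18. Friedel–Crafts acylation of commercial 1,2,3,5-tetramethoxybenzene with methoxyacetyl chloride (AlCl3, Et2O), with the usual loss of the methyl group ortho to the new ketone and flanked by a second methoxyl, should give 1-(2-hydroxy-3,4,6-trimethoxyphenyl)-2-methoxyethan-1-one F1. O-Aroylation with 4 (pyridine, rt) should give 2,3,5-trimethoxy-6-(methoxyacetyl)phenyl 2-methoxybenzoate F2. Baker–Venkataraman rearrangement (KOH, pyridine, 50 °C) should give 1-(2-hydroxy-3,4,6-trimethoxyphenyl)-2-methoxy-3-(2-methoxyphenyl)propane-1,3-dione F3. Cyclodehydration (H2SO4, AcOH, warm) closes ring C to 18, and step 9 follows unchanged.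

Step 5. Electron transfer from the chromate dianion to the pyranone, or conjugate addition at pyranone C2, may compete with acyl substitution. Methylation may also stray to the pyranone carbonyl oxygen (pyrylium formation). The fallback sets out from 7 and returns at 12 by the organometallic form of the Fischer carbene synthesis. Thermal decarboxylation (Cu powder, quinoline, 200 °C) should give 3-methoxy-2-(2-methoxyphenyl)-4H-pyran-4-one F4. Iodination beside the carbonyl (I2, (NH4)2Ce(NO3)6, MeCN) should give 5-iodo-3-methoxy-2-(2-methoxyphenyl)-4H-pyran-4-one F5. Iodine–magnesium exchange (iPrMgCl·LiCl, THF, −40 °C) should give chlorido[5-methoxy-6-(2-methoxyphenyl)-4-oxo-4H-pyran-3-yl]magnesium F6. Addition to Cr(CO)6 should give the chloromagnesium acylpentacarbonylchromate F7, and Me3OBF4 in CH2Cl2 should turn it into 12.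

Step 2. The enaminone anion may decompose before it is acylated, O-acylation may compete with C-acylation, and the ortho-substituted aroyl chloride may react sluggishly. The fallback sets out from 1 and returns at 6, reversing the order of the two condensations. The dianion of 1 (NaH, then n-BuLi, THF, 0 °C) is acylated at the γ-carbon with methyl 2-methoxybenzoate to give methyl 4-methoxy-5-(2-methoxyphenyl)-3,5-dioxopentanoate F8. Condensation of F8 with 2 (toluene, rt → 60 °C) can only occur at the C2 methylene and should pass through 5, which closes to 6 with loss of dimethylamine.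

**Further compounds**

F1 | step 7 | 1-(2-hydroxy-3,4,6-trimethoxyphenyl)-2-methoxyethan-1-one | COCC(=O)c1c(O)c(OC)c(OC)cc1OC
F2 | step 7 | 2,3,5-trimethoxy-6-(methoxyacetyl)phenyl 2-methoxybenzoate | COCC(=O)c1c(OC(=O)c2ccccc2OC)c(OC)c(OC)cc1OC
F3 | step 7 | 1-(2-hydroxy-3,4,6-trimethoxyphenyl)-2-methoxy-3-(2-methoxyphenyl)propane-1,3-dione | COc1ccccc1C(=O)C(OC)C(=O)c1c(O)c(OC)c(OC)cc1OC
F4 | step 5 | 3-methoxy-2-(2-methoxyphenyl)-4H-pyran-4-one | COc1ccccc1-c1occc(=O)c1OC
F5 | step 5 | 5-iodo-3-methoxy-2-(2-methoxyphenyl)-4H-pyran-4-one | COc1ccccc1-c1occ(I)c(=O)c1OC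
F6 | step 5 | chlorido[5-methoxy-6-(2-methoxyphenyl)-4-oxo-4H-pyran-3-yl]magnesium | COc1ccccc1-c1occ([Mg]Cl)c(=O)c1OC
F7 | step 5 | chloromagnesium pentacarbonyl{[5-methoxy-6-(2-methoxyphenyl)-4-oxo-4H-pyran-3-yl]carbonyl}chromate | Cl[Mg+].[O-]C(=[Cr](=C=O)(=C=O)(=C=O)(=C=O)=C=O)c1coc(-c2ccccc2OC)c(OC)c1=O
F8 | step 2 | methyl 4-methoxy-5-(2-methoxyphenyl)-3,5-dioxopentanoate | COC(=O)CC(=O)C(OC)C(=O)c1ccccc1OC
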